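## Retrosynthetic overview

- Target ⇒ cis-fused 1,3-diaryl-tetrahydrothieno[3,4-c]furan: the thiolane ring masks the two cis methyl groups (two C–S hydrogenolyses, with the O-benzyl group removed in the same operation).
- Bicycle ⇒ acyclic pseudo-meso bis(1-arylallyl) ether through one thiyl-radical cascade: the C3–C4 bond closes the oxolane ring first, then the sulfur bridge closes the thiolane ring; C3 and C4 are set from the two carbinol centres.
- Diene ether ⇒ iridium-catalysed asymmetric allylic etherification of an (R)-1-arylallyl alcohol (syringyl part) with a cinnamyl carbonate (veratryl part).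
- Fragments ⇒ syringaldehyde (O-benzylation, catalytic asymmetric vinylation) and methyl 3,4-dimethoxycinnamate (reduction, carbonate formation).

Assumption: the sense of induction of (+)-MIB (R carbinol) and of the (Sa,Sc,Sc) phosphoramidite (S at the new C–O centre) is taken from the usual benzaldehyde and cinnamyl carbonate correlations, from memory; if a test run shows the opposite sense, the enantiomeric ligand is used.

## Route

Step 1
Reactants: 1 4-hydroxy-3,5-dimethoxybenzaldehyde (syringaldehyde)
Product: 2 4-(benzyloxy)-3,5-dimethoxybenzaldehyde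
Conditions: BnBr (1.1 equiv), K2CO3 (1.5 equiv), DMF, 60 °C
Reagents that add atoms: benzyl bromide BrCc1ccccc1
Why: Williamson O-alkylation of the phenoxide masks the phenol, which would otherwise compete as an O-nucleophile in step 5 and quench the radicals of step 6; no stereocentre is formed.

Step 2
Reactants: 2 4-(benzyloxy)-3,5-dimethoxybenzaldehyde
Product: 3 (1R)-1-[4-(benzyloxy)-3,5-dimethoxyphenyl]prop-2-en-1-ol
Conditions: (CH2=CH)2Zn (1.5 equiv, from CH2=CHMgBr and ZnCl2 in Et2O, magnesium salts removed with 1,4-dioxane), (+)-MIB (5 mol %), toluene, −20 → 0 °C; aq NH4Cl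
Reagents that add atoms: divinylzinc C=C[Zn]C=C (made in the flask from vinylmagnesium bromide C=C[Mg]Br and ZnCl2)
Why: Amino-alcohol-catalysed enantioselective addition of a dialkenylzinc to an aldehyde, in which the ligand-bound zinc delivers the vinyl group to the Re face and sets the R carbinol centre (the future C2).

Step 3
Reactants: 4 methyl (2E)-3-(3,4-dimethoxyphenyl)prop-2-enoate
Product: 5 (2E)-3-(3,4-dimethoxyphenyl)prop-2-en-1-ol
Conditions: i-Bu2AlH (2.2 equiv), CH2Cl2, −78 → 0 °C; aq KNaC4H4O6 (potassium sodium tartrate)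
Reagents that add atoms: none
Why: 1,2-Reduction of the conjugated ester by the aluminium hydride at low temperature gives the allylic alcohol and leaves the E alkene untouched; no stereocentre is formed.

Step 4
Reactants: 5 (2E)-3-(3,4-dimethoxyphenyl)prop-2-en-1-ol
Product: 6 tert-butyl (2E)-3-(3,4-dimethoxyphenyl)prop-2-en-1-yl carbonate
Conditions: Boc2O (1.3 equiv), DMAP (10 mol %), MeCN, 0 °C → rt
Reagents that add atoms: di-tert-butyl dicarbonate CC(C)(C)OC(=O)OC(=O)OC(C)(C)C
Why: DMAP-catalysed O-acylation gives the linear allylic tert-butyl carbonate, whose leaving group (CO2 plus tert-butoxide) does not compete as a nucleophile in step 5.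

Step 5
Reactants: 3 (1R)-1-[4-(benzyloxy)-3,5-dimethoxyphenyl]prop-2-en-1-ol; 6 tert-butyl (2E)-3-(3,4-dimethoxyphenyl)prop-2-en-1-yl carbonate
Product: 9 2-(benzyloxy)-5-[(1R)-1-{[(1S)-1-(3,4-dimethoxyphenyl)prop-2-en-1-yl]oxy}prop-2-en-1-yl]-1,3-dimethoxybenzene, via lithium alkoxide 7 (not isolated), via copper alkoxide 8 (not isolated)
Conditions: 3, n-BuLi (1.0 equiv), THF, 0 °C; CuI (1.0 equiv), rt; then 6 (1.2 equiv), [Ir(cod)Cl]2 (2 mol %), (Sa,Sc,Sc)-BINOL N,N-bis(1-phenylethyl)phosphoramidite (4 mol %, pre-activated with n-PrNH2), THF, rt; aq NH4Cl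
Reagents that add atoms: none
Why: Iridium-catalysed branched-selective asymmetric allylic etherification, in which the soft copper alkoxide (its R centre untouched) attacks the aryl-bearing terminus of the allyliridium complex on the face fixed by the ligand, setting the new S centre (the future C5) under catalyst control so that any S enantiomer left in 3 ends up in a separable diastereomer.

Step 6
Reactants: 9 2-(benzyloxy)-5-[(1R)-1-{[(1S)-1-(3,4-dimethoxyphenyl)prop-2-en-1-yl]oxy}prop-2-en-1-yl]-1,3-dimethoxybenzene
Product: 12 (1R,3S,3aS,6aR)-1-[4-(benzyloxy)-3,5-dimethoxyphenyl]-3-(3,4-dimethoxyphenyl)-3a,4,6,6a-tetrahydro-1H,3H-thieno[3,4-c]furan, via thioalkyl radical 10 (not isolated), via oxolanylmethyl radical 11 (not isolated)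
Conditions: (t-BuS)2 (3 equiv), hν (Pyrex, 300–350 nm), degassed t-BuOH, 70 °C, 0.005 M
Reagents that add atoms: di-tert-butyl disulfide CC(C)(C)SSC(C)(C)C
Why: Proposed new method: t-BuS• from photolysis of the disulfide adds to the terminal CH2 of either vinyl group, the secondary radical 10 closes 5-exo through a Beckwith–Houk chair with both aryl groups pseudo-equatorial (giving 2,3-trans, 3,4-cis, 4,5-trans, so C3 and C4 are set from the two carbinol centres), and the primary radical 11 then attacks its own sulfur atom in a five-membered intramolecular homolytic substitution that expels t-Bu• (ending as t-Bu2S) and is possible only for the cis pair, so that oxolane and thiolane form in one operation; the closest known chemistry is the thiyl-radical addition–cyclisation of 1,6-dienes (diallyl ethers give cis-3,4-disubstituted oxolanes) combined with ring-closing homolytic substitution at sulfide sulfur with loss of a tert-butyl radical (about 10^3 to 10^4 per second), which should win here because the medium is dilute and free of hydrogen donors.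

Step 7
Reactants: 12 (1R,3S,3aS,6aR)-1-[4-(benzyloxy)-3,5-dimethoxyphenyl]-3-(3,4-dimethoxyphenyl)-3a,4,6,6a-tetrahydro-1H,3H-thieno[3,4-c]furan
Product: 14 4-[(2R,3R,4S,5S)-5-(3,4-dimethoxyphenyl)-3,4-dimethyloxolan-2-yl]-2,6-dimethoxyphenol, via benzyl ether 13 (not isolated)
Conditions: Raney Ni (W-2, excess), H2 (1 atm), EtOH, 50 °C
Reagents that add atoms: none
Why: Raney-nickel desulfurisation (hydrogenolysis of both C–S bonds) turns the CH2–S–CH2 bridge into the two cis methyl groups without touching any stereocentre, and the same nickel/H2 system cleaves the aryl benzyl ether by hydrogenolysis, while the hindered, electron-rich dibenzylic C–O bonds of the oxolane are the slowest benzylic ethers towards nickel.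

## Compound list

1 | 4-hydroxy-3,5-dimethoxybenzaldehyde (syringaldehyde) | COc1cc(C=O)cc(OC)c1O | starting material
2 | 4-(benzyloxy)-3,5-dimethoxybenzaldehyde | COc1cc(C=O)cc(OC)c1OCc1ccccc1 | intermediate
3 | (1R)-1-[4-(benzyloxy)-3,5-dimethoxyphenyl]prop-2-en-1-ol | O[C@@H](c1cc(OC)c(OCc2ccccc2)c(OC)c1)C=C | intermediate
4 | methyl (2E)-3-(3,4-dimethoxyphenyl)prop-2-enoate | COC(=O)/C=C/c1ccc(OC)c(OC)c1 | starting material
5 | (2E)-3-(3,4-dimethoxyphenyl)prop-2-en-1-ol | OC/C=C/c1ccc(OC)c(OC)c1 | intermediate
6 | tert-butyl (2E)-3-(3,4-dimethoxyphenyl)prop-2-en-1-yl carbonate | CC(C)(C)OC(=O)OC/C=C/c1ccc(OC)c(OC)c1 | intermediate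
7 | lithium (1R)-1-[4-(benzyloxy)-3,5-dimethoxyphenyl]prop-2-en-1-olate | [Li+].[O-][C@@H](c1cc(OC)c(OCc2ccccc2)c(OC)c1)C=C | intermediate
8 | copper (1R)-1-[4-(benzyloxy)-3,5-dimethoxyphenyl]prop-2-en-1-olate (monovalent copper) | [Cu]O[C@@H](c1cc(OC)c(OCc2ccccc2)c(OC)c1)C=C | intermediate
9 | 2-(benzyloxy)-5-[(1R)-1-{[(1S)-1-(3,4-dimethoxyphenyl)prop-2-en-1-yl]oxy}prop-2-en-1-yl]-1,3-dimethoxybenzene | COc1ccc([C@H](C=C)O[C@@H](c2cc(OC)c(OCc3ccccc3)c(OC)c2)C=C)cc1OC | intermediate
10 | secondary radical from addition of t-BuS• to the vinyl group on the 3,4-dimethoxyphenyl side of 9 (both carbinol centres as in 9) | COc1ccc([C@H]([CH]CSC(C)(C)C)O[C@@H](c2cc(OC)c(OCc3ccccc3)c(OC)c2)C=C)cc1OC | intermediate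
11 | primary radical: oxolane with the ring configuration of 13, carrying CH2• at C3 and CH2S-t-Bu at C4, cis to each other and trans to both aryl groups | COc1ccc([C@H]2O[C@@H](c3cc(OC)c(OCc4ccccc4)c(OC)c3)[C@H]([CH2])[C@@H]2CSC(C)(C)C)cc1OC | intermediate
12 | (1R,3S,3aS,6aR)-1-[4-(benzyloxy)-3,5-dimethoxyphenyl]-3-(3,4-dimethoxyphenyl)-3a,4,6,6a-tetrahydro-1H,3H-thieno[3,4-c]furan (cis-fused, both aryl groups exo) | COc1ccc([C@H]2O[C@@H](c3cc(OC)c(OCc4ccccc4)c(OC)c3)[C@@H]5CSC[C@H]25)cc1OC | intermediate
13 | (2R,3R,4S,5S)-2-[4-(benzyloxy)-3,5-dimethoxyphenyl]-5-(3,4-dimethoxyphenyl)-3,4-dimethyloxolane | COc1ccc([C@H]2O[C@@H](c3cc(OC)c(OCc4ccccc4)c(OC)c3)[C@H](C)[C@@H]2C)cc1OC | intermediate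
14 | 4-[(2R,3R,4S,5S)-5-(3,4-dimethoxyphenyl)-3,4-dimethyloxolan-2-yl]-2,6-dimethoxyphenol | COc1ccc([C@H]2O[C@@H](c3cc(OC)c(O)c(OC)c3)[C@H](C)[C@@H]2C)cc1OC | target

## Step count and risks

Total steps: 7. Longest linear sequence: 5 (1 → 2 → 3 → 9 → 12 → 14, or 4 → 5 → 6 → 9 → 12 → 14).

Steps most likely to fail:

Step 6. The ring-closing homolytic substitution at sulfur is the slow link of the cascade, and t-BuS• can also abstract the doubly activated ether C–H of 9. If hydrogen-quenched monocyclic sulfides dominate, the bicycle is given up. The fallback sets out from 9: thiophenol is added slowly with AIBN in benzene at 80 °C (sulfanyl-radical addition–cyclisation of a 1,6-diene, the chain carried by hydrogen transfer from the thiol). Only the oxolane ring forms, as the pair of regioisomeric cis sulfides, the 4-[(phenylsulfanyl)methyl]-3-methyl oxolane F1 and the 3-[(phenylsulfanyl)methyl]-4-methyl oxolane F2, each with both aryl groups trans to the new substituents. The mixture is treated with Raney Ni and H2 as in step 7; both isomers converge on 13, where the fallback rejoins the route, and then on 14.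

Step 5. The hindered secondary copper alkoxide 8 may attack the allyliridium intermediate too slowly, and both partners ionise easily. The fallback sets out from 5 and uses 3: carbonyldiimidazole converts 5 into the imidazole-1-carboxylate F3, which acylates 3 (cat. DBU, THF) to the mixed allyl carbonate F4. [Ir(cod)Cl]2 with the same phosphoramidite then effects a decarboxylative allylic etherification, closest precedent being aryl allyl carbonates: ionisation, loss of CO2, and collapse of the alkoxide–allyliridium ion pair at the branched terminus. This gives 9, where the fallback rejoins the route.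

Step 7. Raney nickel may also hydrogenolyse a benzylic C–O bond of the oxolane, or leave the benzyl ether partly intact. The fallback sets out from 9 and leaves sulfur out altogether: Mn(dpm)3 (cat.), PhSiH3, t-BuOOH, i-PrOH, rt. This is a reductive radical cyclisation started by hydrogen-atom transfer to a terminal alkene, followed by the same chair 5-exo closure and a second hydrogen-atom transfer. It forms only the oxolane ring and gives 13 directly, where the fallback rejoins the route; 13 is then debenzylated with H2 and 10% Pd/C in EtOAc to 14. No new compound is made.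

Further compounds

F1 | step 6 | analogue of 13 with CH2SPh in place of the C4 methyl group (next to the 3,4-dimethoxyphenyl carbon), same ring configuration as 13 | COc1ccc([C@H]2O[C@@H](c3cc(OC)c(OCc4ccccc4)c(OC)c3)[C@H](C)[C@@H]2CSc5ccccc5)cc1OC
F2 | step 6 | analogue of 13 with CH2SPh in place of the C3 methyl group (next to the benzyloxy-dimethoxyphenyl carbon), same ring configuration as 13 | COc1ccc([C@H]2O[C@@H](c3cc(OC)c(OCc4ccccc4)c(OC)c3)[C@H](CSc5ccccc5)[C@@H]2C)cc1OC
F3 | step 5 | (2E)-3-(3,4-dimethoxyphenyl)prop-2-en-1-yl 1H-imidazole-1-carboxylate | COc1ccc(/C=C/COC(=O)n2ccnc2)cc1OC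
F4 | step 5 | (1R)-1-[4-(benzyloxy)-3,5-dimethoxyphenyl]prop-2-en-1-yl (2E)-3-(3,4-dimethoxyphenyl)prop-2-en-1-yl carbonate | COc1ccc(/C=C/COC(=O)O[C@@H](c2cc(OC)c(OCc3ccccc3)c(OC)c2)C=C)cc1OC
F0 | step 7 | none | none
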